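(The earlier runs and the new flask come from a simulation on assumed constants.)

Amounts first: the winter, spring, Thursday's and Monday's flasks each hold 20 mM of substrate and 21.0 mM of first nucleophile, and Thursday's and Monday's differ in second nucleophile and in time.

| flask | substrate | first nucleophile | second nucleophile | remark | time |
|---|---|---|---|---|---|
| winter | 20 mM | 21 mM | 28 mM | run made earlier |  |
| spring | 20 mM | 21 mM | 79 mM | run made earlier |  |
| Thursday's | 20 mM | 21.0 mM | 50.0 mM |  | 10 h |
| Monday's | 20 mM | 21.0 mM | 25.0 mM |  | 5.0 h |

| run | time / h | target / % | substrate / % |
|---|---|---|---|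
| winter | 0.500 | 2.2 | 94.1 |
| winter | 0.833 | 1.1 | 89.6 |
| winter | 1.33 | 3.1 | 86.3 |
| winter | 2.00 | 5.1 | 81.0 |
| winter | 3.00 | 8.0 | 71.4 |
| winter | 5.00 | 12.7 | 57.2 |
| winter | 8.00 | 17.2 | 41.7 |
| spring | 1.00 | 1.6 | 90.3 |
| spring | 2.00 | 3.0 | 83.0 |
| spring | 3.00 | 5.9 | 72.1 |
| spring | 4.00 | 7.0 | 63.7 |
| spring | 5.00 | 8.0 | 58.9 |
| spring | 6.00 | 7.6 | 49.9 |
| spring | 8.00 | 11.3 | 42.3 |

(readings scatter by 1 percentage point)

* the flask that ends with the higher amount of target, in percent of the substrate charged, or "neither" when 2 percentage points or less lies between them (Thursday's / Monday's / neither)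
* final target, as a percentage of the substrate charged, in Thursday's
* final target, as a percentage of the substrate charged, in Monday's



1. Time. By hand, a longer run consumes more substrate, so I count its time in half-lives. At 8.00 h, the winter run keeps 41.7 % of its substrate and the spring run 42.3 %. These differ by less than the scatter, although the second nucleophile differs. Taking the loss as first order, I get a constant k = 0.108 h⁻¹. The substrate half-life T, the time in which the substrate present halves, is then 6.39 h.

2. Counting. With n = t/T, Thursday's runs 1.56 half-lives, and I estimate its consumed share of substrate at c = 66.2 %. Monday's runs 0.782, and I estimate its share at 41.9 %. By this estimate, Thursday's has twice the half-lives, but less than twice the consumption.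

3. Second nucleophile. By hand, if the second nucleophile competes for the route to target, then raising it with the other charges held lowers the selectivity f, the target found per substrate consumed. At 8.00 h, f reads 0.295 in the winter run and 0.196 in the spring run. Drawing 1/f as a straight line in second nucleophile gives 0.242 for Thursday's and 0.304 for Monday's.

4. My reckoning. The product f·c gives 16.0 % for Thursday's and 12.7 % for Monday's, a gap of 3.3 percentage points against a margin of 2 points.

5. The forecast. It says Thursday's, with 15.6 % (14 % to 17.2 %) and 12.7 % (11.5 % to 13.9 %). Its Thursday's figure is a little below mine, and it calls its gap “modestly above the threshold”.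

6. The flasks. Thursday's ends at 13.5 % and Monday's at 13.1 %, so the answer is neither: the gap of 0.40 points is less than the margin. Both forecast yields fall within tolerance, but its choice of flask does not hold.

    substrate → intermediate (k = 0.00180 min⁻¹)
    first nucleophile + intermediate → target (k = 1.20 L mol⁻¹ min⁻¹)
    second nucleophile + intermediate → other capture product (k = 0.990 L mol⁻¹ min⁻¹)
    intermediate → solvolysis product (k = 0.0160 min⁻¹)
    first nucleophile + target → over-reaction product (k = 0.0430 L mol⁻¹ min⁻¹)

Thursday's count of 1.56 half-lives leaves 33.8 % of the substrate, and the flask holds 34.0 %. Its target of 13.5 % stands below my 16.0 %, with 4.03 % of over-reaction product beside it. Monday's mixture left until 20 h has run 3.13 half-lives, so the count leaves 11.4 % of the substrate, and that flask holds 11.5 %. The product f·c there gives 26.9 % of target, while the flask holds 19.0 % of target and 12.0 % of over-reaction product.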